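The C9–C10 bond of ring B is the disconnection on which the plan rests. Once it is cut, ring A (C1–C5, C10) reads as an arene. Oxygen at C3, C15 at C4, the bond to C6 at C5 and a methyl group at C10 para to the oxygen match a 3-alkyl-2,4-dimethylphenol. In one operation the phenoxide attacks a tethered C9 bromide through C10. Ring B closes, quaternary C10 is set under 1,4-control from C7, and the C3 carbonyl and tetrasubstituted C4=C5 olefin appear. That olefin is kept for the final singlet-oxygen ene reaction. The precursor is methyl (3R)-5-bromo-3-(3-hydroxy-2,6-dimethylbenzyl)pentanoate, reached by enantioselective conjugate addition to a δ-lactone.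

Key step: step 8

Remark: C1–C15 are eudesmane numbers and are used for every intermediate (C6 = benzylic CH2, C7 = first stereocentre, C9 = carbon that carries O and then Br, C10 = arene carbon para to oxygen).
Assumption: the sense of induction of the copper catalyst with a benzylic Grignard reagent cannot be predicted safely. Both ligand enantiomers are sold, so the choice is fixed after the first run by correlating lactone 8 with material from the auxiliary route given as the first fallback.

Step 1
Reactants: 1 2,6-dimethylbenzoic acid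
Product: 2 3-bromo-2,6-dimethylbenzoic acid
Conditions: Br2 (1.0 equiv), AcOH, rt, dark
Reagents that add atoms: bromine, BrBr
Why: Electrophilic aromatic bromination should go to C3, which is ortho to one methyl, para to the other and meta to the carboxyl group, while one equivalent of bromine in the dark holds back dibromination and benzylic bromination.

Step 2
Reactants: 2 3-bromo-2,6-dimethylbenzoic acid
Product: 3 3-methoxy-2,6-dimethylbenzoic acid
Conditions: NaOMe (5 equiv), CuI (10 mol %), MeOH–DMF, 110 °C (sealed); then aq HCl
Reagents that add atoms: sodium methoxide, C[O-].[Na+]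
Why: Ullmann-type copper-catalysed methoxylation of an aryl bromide tolerates the carboxylate, which is shielded by two ortho methyl groups and returns as the acid on acidification.

Step 3
Reactants: 3 3-methoxy-2,6-dimethylbenzoic acid
Product: 4 (3-methoxy-2,6-dimethylphenyl)methanol
Conditions: BH3·SMe2 (2.5 equiv), THF, 0 °C → reflux; then H2O
Reagents that add atoms: none
Why: Borane reduces carboxylic acids through acyloxyboranes even when both ortho positions are blocked, and it leaves the aryl methyl ether alone.

Step 4
Reactants: 4 (3-methoxy-2,6-dimethylphenyl)methanol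
Product: 5 3-methoxy-2,6-dimethylbenzyl chloride
Conditions: SOCl2 (1.2 equiv), CH2Cl2, 0 °C → rt; used crude at once
Reagents that add atoms: thionyl chloride, O=S(Cl)Cl
Why: Chlorodehydroxylation through the chlorosulfite is fast for an electron-rich benzylic alcohol and gives only gaseous by-products, so the sensitive chloride needs no chromatography.

Step 5
Reactants: 5 3-methoxy-2,6-dimethylbenzyl chloride
Product: 6 (3-methoxy-2,6-dimethylbenzyl)magnesium chloride (titrated ether solution)
Conditions: Mg turnings (3 equiv, I2-activated), Et2O, 0 °C, slow addition of 5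
Reagents that add atoms: magnesium, [Mg]
Why: Magnesium inserts into the benzylic C–Cl bond (Grignard formation), and the chloride leaving group, excess metal, slow addition and the two ortho methyl groups together hold back Wurtz coupling.

Step 6
Reactants: 6 (3-methoxy-2,6-dimethylbenzyl)magnesium chloride; 7 5,6-dihydro-2H-pyran-2-one
Product: 8 (4S)-4-(3-methoxy-2,6-dimethylbenzyl)oxan-2-one
Conditions: CuBr·SMe2 (5 mol %), Josiphos-type ferrocenyl bisphosphine (6 mol %), t-BuOMe, −75 °C, 6 added over 3 h; then MeOH, aq NH4Cl
Reagents that add atoms: none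
Why: Copper-catalysed enantioselective conjugate addition of Grignard reagents is established for this unsaturated δ-lactone with ferrocenyl bisphosphines; it forms C6–C7 and sets C7 by catalyst control, while low temperature and slow addition suppress uncatalysed carbonyl attack.

Step 7
Reactants: 8 (4S)-4-(3-methoxy-2,6-dimethylbenzyl)oxan-2-one
Product: 10 methyl (3R)-5-bromo-3-(3-hydroxy-2,6-dimethylbenzyl)pentanoate, via bromo acid 9 (not isolated)
Conditions: BBr3 (3.5 equiv), CH2Cl2, −78 °C → rt; then MeOH, 0 → 40 °C
Reagents that add atoms: boron tribromide, BrB(Br)Br; methanol, CO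
Why: Boron tribromide cleaves both boron-activated alkyl–oxygen bonds (aryl ether demethylation and SN2 opening of the lactone at C9), and the HBr released by the methanol quench drives Fischer esterification, with C7 untouched and renamed R only because bromine raises the rank of the C8–C9 arm.

Step 8
Reactants: 10 methyl (3R)-5-bromo-3-(3-hydroxy-2,6-dimethylbenzyl)pentanoate
Product: 12 methyl (7R,10S)-3-oxo-13-noreudesma-1,4-dien-12-oate, via caesium phenoxide 11 (not isolated)
Conditions: Cs2CO3 (1.5 equiv), 4 Å MS, DMF, 65 °C, 10 added by syringe pump over 10 h (final 4 mM), Ar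
Reagents that add atoms: none
Why: Caesium carbonate converts phenol 10 into phenoxide 11, whose para carbon C10 displaces bromide from C9 in an intramolecular SN2 reaction, so one event forms the C9–C10 bond, closes ring B and turns the arene into the cross-conjugated dienone with quaternary C10. The closest known reaction type is the base-mediated alkylative dearomatisation of phenols by a tethered halide or sulfonate (Winstein–Masamune reaction, Ar2-6 participation). Ring B closes in the 6-(enolendo)-exo-tet mode, which is allowed because the four-atom tether lets C9 meet the p lobe of C10 at right angles to the ring plane with bromide leaving collinearly. C10 is controlled by C7, because in the chair-like transition state the CH2CO2Me arm sits equatorial and C9 bonds to the face that leaves the C10 methyl axial on ring B and cis to that arm, which is the (7R,10S) series of the target. The step needs C10 to win over the equally distant ortho carbon C4 and over oxygen: the loose caesium ion pair in DMF removes cation assistance next to oxygen, the para carbon has the larger HOMO coefficient and leads to the more stable cross-conjugated dienone, the meta tether cannot reach oxygen within the molecule, and slow addition at millimolar concentration suppresses O-alkylation between molecules. C7 is not acidic, and phenoxide and carbonate are too weak to enolise the ester or eliminate the primary bromide.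

Step 9
Reactants: 12 methyl (7R,10S)-3-oxo-13-noreudesma-1,4-dien-12-oate
Product: 13 methyl (7R,10S)-3-oxo-13-noreudesm-4-en-12-oate
Conditions: H2 (1 atm), RhCl(PPh3)3 (5 mol %), toluene–EtOH 1:1, rt
Reagents that add atoms: none
Why: Hydrogenation with the Wilkinson catalyst is highly sensitive to olefin substitution, so it should saturate only the disubstituted C1=C2 bond, as is known for 4-methyl-1,4-dien-3-ones, and leave the tetrasubstituted C4=C5 bond and the ester.

Step 10
Reactants: 13 methyl (7R,10S)-3-oxo-13-noreudesm-4-en-12-oate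
Product: 14 methyl (3S,7R,10S)-3-hydroxy-13-noreudesm-4-en-12-oate (3β-OH)
Conditions: NaBH4 (1.1 equiv), CeCl3·7H2O (1.1 equiv), MeOH, −40 → 0 °C
Reagents that add atoms: none
Why: Luche 1,2-reduction delivers hydride axially on the α face, anti to the axial C10 methyl, which should give the equatorial 3β (3S) allylic alcohol and spare the ester.

Step 11
Reactants: 14 methyl (3S,7R,10S)-3-hydroxy-13-noreudesm-4-en-12-oate
Product: 16 methyl (3S,7R,10S)-13-(dimethylamino)-3-hydroxyeudesm-4-en-12-oate (C11 epimers), via dilithium alkoxide enolate 15 (not isolated)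
Conditions: LDA (2.3 equiv, commercial solution), THF, −78 °C; CH2=NMe2+ I− (2.5 equiv), −78 °C → rt; H2O
Reagents that add atoms: N,N-dimethylmethyleneiminium iodide (Eschenmoser's salt), C=[N+](C)C.[I-]
Why: Two equivalents of base make protection of the alcohol unnecessary, the enolate carbon of 15 attacks the iminium salt (Mannich reaction), the C11 centre is formed as a mixture that the next step erases, and the alkoxide returns as the alcohol on aqueous work-up.

Step 12
Reactants: 16 methyl (3S,7R,10S)-13-(dimethylamino)-3-hydroxyeudesm-4-en-12-oate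
Product: 18 methyl (3S,7R,10S)-3-hydroxyeudesma-4,11(13)-dien-12-oate, via trimethylammonium iodide 17 (not isolated)
Conditions: MeI (10 equiv), MeOH, rt; evaporate; sat aq NaHCO3–CH2Cl2, rt
Reagents that add atoms: none
Why: N-Quaternisation followed by E1cB (Hofmann-type) loss of trimethylamine under bicarbonate should give the C11(13) acrylate, and neither reagent touches the neutral secondary alcohol or the C4=C5 bond.

Step 13
Reactants: 18 methyl (3S,7R,10S)-3-hydroxyeudesma-4,11(13)-dien-12-oate; 19 angelic acid
Product: 21 methyl (3S,7R,10S)-3-[(Z)-2-methylbut-2-enoyloxy]eudesma-4,11(13)-dien-12-oate, via mixed anhydride 20 (not isolated)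
Conditions: 19, 2,4,6-Cl3C6H2COCl, Et3N, toluene, rt; then 18, 75 °C, trace BHT, no DMAP
Reagents that add atoms: none
Why: Yamaguchi-type mixed-anhydride esterification without a nucleophilic pyridine catalyst acylates the equatorial alcohol at the less hindered angeloyl carbonyl with retention at C3, and it avoids the addition–elimination path that turns angelates into tiglates.

Step 14
Reactants: 21 methyl (3S,7R,10S)-3-[(Z)-2-methylbut-2-enoyloxy]eudesma-4,11(13)-dien-12-oate
Product: 22 methyl (3S,5S,7R,10S)-3-[(Z)-2-methylbut-2-enoyloxy]-5-hydroperoxyeudesma-4(15),11(13)-dien-12-oate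
Conditions: O2, tetraphenylporphyrin (0.5 mol %), CH2Cl2, −20 °C, visible light (>500 nm); concentrate cold, no reductant
Reagents that add atoms: dioxygen, O=O
Why: In the Schenck ene reaction the electron-rich tetrasubstituted C4=C5 bond should react far faster than the two electron-poor conjugated ester olefins, and oxygen should approach the α face anti to the axial C10 methyl and the 3β-acyloxy group, bond to C5 (5S) and take a hydrogen from the C15 methyl geminal to the bulky C3 substituent, since on that face C6 offers only an equatorial hydrogen and the C3–H is deactivated by the acyloxy group.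

Compound list
1 | 2,6-dimethylbenzoic acid | Cc1cccc(C)c1C(=O)O | starting material
2 | 3-bromo-2,6-dimethylbenzoic acid | Cc1ccc(Br)c(C)c1C(=O)O | intermediate
3 | 3-methoxy-2,6-dimethylbenzoic acid | COc1ccc(C)c(C(=O)O)c1C | intermediate
4 | (3-methoxy-2,6-dimethylphenyl)methanol | COc1ccc(C)c(CO)c1C | intermediate
5 | 3-methoxy-2,6-dimethylbenzyl chloride | COc1ccc(C)c(CCl)c1C | intermediate
6 | (3-methoxy-2,6-dimethylbenzyl)magnesium chloride | COc1ccc(C)c(C[Mg]Cl)c1C | intermediate
7 | 5,6-dihydro-2H-pyran-2-one | O=C1C=CCCO1 | starting material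
8 | (4S)-4-(3-methoxy-2,6-dimethylbenzyl)oxan-2-one | O=C1C[C@@H](Cc2c(C)ccc(OC)c2C)CCO1 | intermediate
9 | (3R)-5-bromo-3-(3-hydroxy-2,6-dimethylbenzyl)pentanoic acid | OC(=O)C[C@@H](Cc1c(C)ccc(O)c1C)CCBr | intermediate
10 | methyl (3R)-5-bromo-3-(3-hydroxy-2,6-dimethylbenzyl)pentanoate | COC(=O)C[C@@H](Cc1c(C)ccc(O)c1C)CCBr | intermediate
11 | caesium phenoxide of 10 | COC(=O)C[C@@H](Cc1c(C)ccc([O-])c1C)CCBr.[Cs+] | intermediate
12 | methyl 2-[(2R,4aS)-4a,8-dimethyl-7-oxo-1,2,3,4,4a,7-hexahydronaphthalen-2-yl]acetate (C10 methyl cis to the C7 arm) | COC(=O)C[C@@H]1CC[C@@]2(C)C=CC(=O)C(C)=C2C1 | intermediate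
13 | methyl 2-[(2R,4aS)-4a,8-dimethyl-7-oxo-1,2,3,4,4a,5,6,7-octahydronaphthalen-2-yl]acetate | COC(=O)C[C@@H]1CC[C@@]2(C)CCC(=O)C(C)=C2C1 | intermediate
14 | methyl 2-[(2R,4aS,7S)-7-hydroxy-4a,8-dimethyl-1,2,3,4,4a,5,6,7-octahydronaphthalen-2-yl]acetate (3β-OH) | COC(=O)C[C@@H]1CC[C@@]2(C)CC[C@H](O)C(C)=C2C1 | intermediate
15 | dilithium alkoxide enolate of 14 | COC([O-])=C[C@@H]1CC[C@@]2(C)CC[C@H]([O-])C(C)=C2C1.[Li+].[Li+] | intermediate
16 | methyl (3S,7R,10S)-13-(dimethylamino)-3-hydroxyeudesm-4-en-12-oate, C11 epimers | COC(=O)C(CN(C)C)[C@@H]1CC[C@@]2(C)CC[C@H](O)C(C)=C2C1 | intermediate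
17 | trimethylammonium iodide of 16 | COC(=O)C(C[N+](C)(C)C)[C@@H]1CC[C@@]2(C)CC[C@H](O)C(C)=C2C1.[I-] | intermediate
18 | methyl (3S,7R,10S)-3-hydroxyeudesma-4,11(13)-dien-12-oate | C=C(C(=O)OC)[C@@H]1CC[C@@]2(C)CC[C@H](O)C(C)=C2C1 | intermediate
19 | angelic acid, (Z)-2-methylbut-2-enoic acid | C/C=C(/C)C(=O)O | starting material
20 | angelic 2,4,6-trichlorobenzoic anhydride | C/C=C(/C)C(=O)OC(=O)c1c(Cl)cc(Cl)cc1Cl | intermediate
21 | methyl (3S,7R,10S)-3-angeloyloxyeudesma-4,11(13)-dien-12-oate | C=C(C(=O)OC)[C@@H]1CC[C@@]2(C)CC[C@H](OC(=O)/C(C)=C\C)C(C)=C2C1 | intermediate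
22 | methyl (3S,5S,7R,10S)-3-angeloyloxy-5-hydroperoxyeudesma-4(15),11(13)-dien-12-oate (3β-OAng, 5α-OOH, 7β side chain, 10β-Me) | C=C(C(=O)OC)[C@@H]1CC[C@@]2(C)CC[C@H](OC(=O)/C(C)=C\C)C(=C)[C@]2(OO)C1 | target

Total step count: 14. Longest linear sequence: 14 steps (1 → 22). Compounds 7 and 19 are bought.

Steps most likely to fail

Step 6.
- **What may go wrong:** Enantioselection may erode, because a benzylic Grignard reagent with two ortho substituents lies outside the usual alkyl series. Uncatalysed addition may also compete, and reagent may be lost to homocoupling.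
- **Fallback (auxiliary control in place of catalysis):** It sets out from benzyl chloride 5 and comes back at lactone 8. (R)-4-Benzyloxazolidin-2-one is N-acylated (n-BuLi, methyl 4-chloro-4-oxobutanoate) to the succinyl oxazolidinone F1. Its sodium enolate (NaHMDS, THF, −78 °C) is alkylated with 5 and NaI on the face away from the benzyl group (Evans alkylation) to give imide F2. LiOH/H2O2 at 0 °C removes the auxiliary and gives the (R)-benzylsuccinic acid 4-methyl ester F3. Oxalyl chloride gives acid chloride F4, and diazomethane gives diazoketone F5. Silver-benzoate-catalysed Wolff rearrangement in aqueous THF (Arndt–Eistert homologation, retention at C7) gives the glutaric half-ester F6. BH3·SMe2 at 0 °C reduces only the acid to hydroxy ester F7, which closes to 8 with catalytic TsOH in toluene.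

Step 8.
- **What may go wrong:** The ring may close at the ortho carbon C4 instead of the para carbon. O-alkylation between molecules may give oligomers. The facial bias from C7 may be weak.
- **Fallback (acid-triggered closure with a far stronger electrophile and no free phenoxide):** It sets out from benzyl chloride 5, follows the first fallback as far as diazoketone F5, and comes back at dienone 12. In CF3CO2H–CH2Cl2 at −20 °C, F5 is protonated to an α-keto diazonium ion. The anisole ring traps this ion through its para carbon (acid-promoted Ar2-6 diazoketone cyclisation). The resulting O-methyl oxocarbenium ion is hydrolysed on work-up to the 3,8-dioxo dienone F8. Any epimerisation at C7, now α to a ketone, converges on the wanted equatorial arm. The saturated C8 ketone reacts selectively with TsNHNH2, because the cross-conjugated C3 carbonyl is inert, and gives tosylhydrazone F9. Catecholborane followed by NaOAc·3H2O reduces F9 to the CH2 of 12.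

Step 14.
- **What may go wrong:** Hydrogen may be abstracted from C6 or C3 instead of C15. Oxygen may attack the β face. The angelate may suffer slow photo-oxidation or Z/E scrambling during long irradiation. The free hydroperoxide may break down on purification.
- **Fallback (peroxide first, angelate last):** It sets out from hydroxy acrylate 18 and comes back at target 22. TBSCl and imidazole give silyl ether F10, whose larger C3 substituent reinforces both the geminal directing effect and the shielding of the β face. Photooxygenation under the conditions of step 14 gives hydroperoxide F11. 2-Methoxypropene with PPTS masks the OOH group as the 2-methoxyprop-2-yl perketal F12. TBAF buffered with AcOH frees alcohol F13. Mixed anhydride 20 in toluene at 60 °C gives the angelate perketal F14. AcOH–THF–H2O at rt then releases 22.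

Further compounds
F1 | step 6 | (R)-4-benzyl-3-(4-methoxy-4-oxobutanoyl)oxazolidin-2-one | COC(=O)CCC(=O)N1[C@H](Cc2ccccc2)COC1=O
F2 | step 6 | methyl (3R)-4-[(4R)-4-benzyl-2-oxooxazolidin-3-yl]-3-(3-methoxy-2,6-dimethylbenzyl)-4-oxobutanoate | COC(=O)C[C@@H](Cc1c(C)ccc(OC)c1C)C(=O)N1[C@H](Cc2ccccc2)COC1=O
F3 | step 6 | (2R)-4-methoxy-2-(3-methoxy-2,6-dimethylbenzyl)-4-oxobutanoic acid | COC(=O)C[C@@H](Cc1c(C)ccc(OC)c1C)C(=O)O
F4 | step 6 | methyl (3R)-4-chloro-3-(3-methoxy-2,6-dimethylbenzyl)-4-oxobutanoate | COC(=O)C[C@@H](Cc1c(C)ccc(OC)c1C)C(=O)Cl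
F5 | step 6 | methyl (3R)-5-diazo-3-(3-methoxy-2,6-dimethylbenzyl)-4-oxopentanoate | COC(=O)C[C@@H](Cc1c(C)ccc(OC)c1C)C(=O)C=[N+]=[N-]
F6 | step 6 | (3S)-5-methoxy-3-(3-methoxy-2,6-dimethylbenzyl)-5-oxopentanoic acid | COC(=O)C[C@@H](Cc1c(C)ccc(OC)c1C)CC(=O)O
F7 | step 6 | methyl (3S)-5-hydroxy-3-(3-methoxy-2,6-dimethylbenzyl)pentanoate | COC(=O)C[C@@H](Cc1c(C)ccc(OC)c1C)CCO
F8 | step 8 | methyl (7R,10S)-3,8-dioxo-13-noreudesma-1,4-dien-12-oate | COC(=O)C[C@@H]1C(=O)C[C@@]2(C)C=CC(=O)C(C)=C2C1
F9 | step 8 | C8 tosylhydrazone of F8 | COC(=O)C[C@@H]1C(=NNS(=O)(=O)c3ccc(C)cc3)C[C@@]2(C)C=CC(=O)C(C)=C2C1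
F10 | step 14 | methyl (3S,7R,10S)-3-(tert-butyldimethylsilyloxy)eudesma-4,11(13)-dien-12-oate | C=C(C(=O)OC)[C@@H]1CC[C@@]2(C)CC[C@H](O[Si](C)(C)C(C)(C)C)C(C)=C2C1
F11 | step 14 | methyl (3S,5S,7R,10S)-3-(tert-butyldimethylsilyloxy)-5-hydroperoxyeudesma-4(15),11(13)-dien-12-oate | C=C(C(=O)OC)[C@@H]1CC[C@@]2(C)CC[C@H](O[Si](C)(C)C(C)(C)C)C(=C)[C@]2(OO)C1
F12 | step 14 | 2-methoxyprop-2-yl perketal of F11 | C=C(C(=O)OC)[C@@H]1CC[C@@]2(C)CC[C@H](O[Si](C)(C)C(C)(C)C)C(=C)[C@]2(OOC(C)(C)OC)C1
F13 | step 14 | methyl (3S,5S,7R,10S)-3-hydroxy-5-(2-methoxyprop-2-ylperoxy)eudesma-4(15),11(13)-dien-12-oate | C=C(C(=O)OC)[C@@H]1CC[C@@]2(C)CC[C@H](O)C(=C)[C@]2(OOC(C)(C)OC)C1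
F14 | step 14 | methyl (3S,5S,7R,10S)-3-angeloyloxy-5-(2-methoxyprop-2-ylperoxy)eudesma-4(15),11(13)-dien-12-oate | C=C(C(=O)OC)[C@@H]1CC[C@@]2(C)CC[C@H](OC(=O)/C(C)=C\C)C(=C)[C@]2(OOC(C)(C)OC)C1
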